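Readings and results were computed with constants of no real substance, and the scatter is random.

A small charge of free catalyst turns over the starting material with partner, and the earlier runs show how fast.

| setting | violet | green | blue | Tuesday's | Monday's | Friday's | Thursday's | Sunday's |
|---|---|---|---|---|---|---|---|---|
| starting material | 5.1 mM | 16 mM | 33 mM | 20 mM | 6.0 mM | 20 mM | 40 mM | 20 mM |
| partner | 1.3 equiv | 1.3 equiv | 1.3 equiv | 1.30 equiv | 1.30 equiv | 2.00 equiv | 5.20 equiv | 1.30 equiv |
| second substrate | 5 equiv (in portions, 2) | 5 equiv (in portions, 2) | 5 equiv (in portions, 2) | 5.00 equiv (in portions, 2) | 2.50 equiv (in portions, 2) | 5.00 equiv (in portions, 2) | 5.00 equiv (in portions, 2) | 5.00 equiv (in portions, 2) |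
| free catalyst | 0.1 mol% | 0.1 mol% | 0.1 mol% | 0.2 mol% | 0.03 mol% | 0.1 mol% | 0.05 mol% | 0.1 mol% |
| remark | run made earlier; portions every 12 min | run made earlier; portions every 12 min | run made earlier; portions every 12 min | the portions of second substrate follow each other after 12 min, the first at the start | the portions of second substrate follow each other after 12 min, the first at the start | the portions of second substrate follow each other after 12 min, the first at the start | the portions of second substrate follow each other after 12 min, the first at the start | the portions of second substrate follow each other after 12 min, the first at the start |
| time |  |  |  | 1.0 h | 1.0 h | 1.0 h | 1.0 h | 1.0 h |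

| run | time / min | target / % |
|---|---|---|
| violet | 5.00 | 0 |
| violet | 15.0 | 5 |
| violet | 25.0 | 3 |
| violet | 40.0 | 7 |
| green | 10.0 | 16 |
| green | 20.0 | 25 |
| green | 30.0 | 31 |
| green | 40.0 | 29 |
| blue | 3.00 | 18 |
| blue | 8.00 | 34 |
| blue | 20.0 | 49 |
| blue | 40.0 | 46 |

(each reading ± 2 percentage points)

- a reading or a percentage of target counts all its forms, free or not

1. the flasks by amount of target, in percent of the starting material charged, highest first, at 1.0 h (Tuesday's / Monday's / Friday's / Thursday's / Sunday's)
2. the same order at 3.0 min (Tuesday's / Monday's / Friday's / Thursday's / Sunday's)
3. the amount of target, in percent of the starting material charged of the flask you put first, at 1.0 h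
4. the amount of target, in percent of the starting material charged of the flask you put last, at 1.0 h

The three runs keep the recipe and change the dilution, so [partner] and [free catalyst] rise together with [starting material]. The first readings of target climb steeply along that series. The reckoning here treats early loss of starting material as pseudo-first-order, with a rate constant proportional to [partner][free catalyst]. That is an assumption: these runs cannot separate partner from second substrate. The blue run's first reading gives the scale, N, the count of e-fold falls of starting material at that reading:

N(blue, 3.00 min) = 0.198

N(flask) = N(blue) × ([partner][free catalyst] of the flask / the same in blue) × (t / 3.00 min)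

N says how many e-fold falls of starting material the charges could deliver if they never ran down, and the target share is then 1 − exp(−N). The green reading at 20.0 min has N = 0.311, which gives 26.7 % against 25 % read. The blue reading at 40.0 min gives 92.9 % against 46 % read, so in the blue run the one number fails by that time.

At 3.0 min:

Thursday's: N = 0.583, target 44.2 %

Tuesday's: N = 0.146, target 13.6 %

Friday's: N = 0.112, target 10.6 %

Sunday's: N = 0.0729, target 7.03 %

Monday's: N = 0.00197, target 0.197 %

At 1.0 h, Monday's reaches N = 0.0394, still in the range that held, so its target should be 3.86 %. The other four flasks have large N by then, so N ranks them in the same order but gives no amount. Sunday's has the recipe of the runs at a [starting material] between green's and blue's, so it should fall between their last readings, 29 % and 46 %.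

The forecast held that “the catalyst is apparently dying or being inhibited” and gave Thursday's > Tuesday's > Friday's > Sunday's > Monday's at 1.0 h and Thursday's > Tuesday's > Friday's > Sunday's > Monday's at 3.0 min, with 85 % for the first flask and 2 % for the last at 1.0 h.

At 1.0 h the flasks stand Thursday's > Friday's > Tuesday's > Sunday's > Monday's, from 65.3 % to 3.67 %, so Friday's passes Tuesday's; at 3.0 min they stand Thursday's > Tuesday's > Friday's > Sunday's > Monday's.

    starting material + partner + free catalyst → free catalyst + target (k = 58000 M⁻² min⁻¹)
    second substrate + partner + free catalyst → free catalyst + second product (k = 16000 M⁻² min⁻¹)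
    free catalyst + target ⇌ idle complex (K = 30.0 M⁻¹, k = 2.20 M⁻¹ min⁻¹)
    second substrate + free catalyst → spent catalyst (k = 0.0150 M⁻¹ min⁻¹)
    target → over-reaction product (k = 0.00770 min⁻¹)

Monday's holds 0.241 % target at 3.0 min, where N gave 0.197 %. Monday's neighbour with 0.12 mol% free catalyst holds 12.5 % at 1.0 h, where N gives 14.6 %. In Thursday's, with the other concentrations held at their charge, starting material has a half-life of 2.9 min by its step to target, far shorter than the 1.5 h half-life of free target going to over-reaction product. At 1.0 h, Thursday's holds 1.46 % starting material, 65.3 % target and 33.2 % over-reaction product.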